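## The problem

Target 18 has a single ring, an oxolane (O1, C2–C5), with three contiguous substituents: a 3-hydroxy-4-methoxyphenyl group on C2, a hydroxymethyl group on C3 and a 3-hydroxy-4-methoxybenzoyl group on C4. The configuration is 2S,3R,4S, so both neighbouring pairs are trans. A synthesis has to close one cyclic ether, attach the same arene twice (once to a carbinol-level carbon, once to a carbonyl carbon) and fix three stereocentres. The centres are not equal. C2 is a benzylic ether carbon that no base can invert, C4 lies α to the ketone and can be equilibrated, and C3 becomes equilibrable whenever its side-chain carbon is at the aldehyde level. One external source of chirality at C2 can therefore command the other two through thermodynamics, the all-trans isomer being the most stable. The C2–O1 bond is a para-alkoxybenzylic ether: acid ionises it (racemising an open-chain precursor, epimerising the ring) and hydrogen can cleave it, so acid must be kept out and the last deprotection must be gentle. The two phenols must be masked through organometallic and oxidative steps, the ring oxygen sits β to both carbonyl-level carbons, and the 3,4-cis hydroxy ketone would close to a hemiketal. The enabling feature is the chain O=C–C4–C3–CH2–O: the ketone carbon on C4 and the carbinol carbon on C3 are 1,4-dioxygenated and sit on adjacent ring carbons, so they can be read as the two ends of a cleaved cyclobutene fused across C3–C4. A cyclobutanone fused in that way to an oxolane is what an intramolecular keteniminium–alkene [2+2] of an allyl-ether-tethered amide delivers, with both rings closing together.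

## Retrosynthesis

**18 ⇒ 17.** The two phenolic O–H bonds are traced back to O–benzyl bonds. Benzyl is chosen over silyl (labile to amidine base and fluoride-free organometallic work is fine, but aryl silyl ethers are cleaved under the epimerisation conditions) and over acetal groups (attacked by Tf2O). It survives every reagent of the route and leaves under neutral hydrogenolysis. The forward step must spare the aryl ketone and the benzylic C2–O1 bond.

**17 ⇒ 16 ⇒ 15.** No skeletal bond is cut here. The hydroxymethyl group is taken back to a formyl group (16), and the all-trans keto aldehyde 16 to its 3,4-cis isomer 15. Equilibrating at the keto aldehyde stage rather than after reduction is preferred, because there both C3 and C4 are enolisable and the mixture can drain to the all-trans isomer whatever the earlier diastereoselectivity was. After reduction the cis isomer would be held as a hemiketal. The forward steps need a mild base and a hydride that discriminates aldehyde from electron-rich aryl ketone.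

**15 ⇒ 13.** The ketone carbon and the aldehyde carbon are reconnected as a C=C bond, giving the 1-arylcyclobutene 13. Compared with attaching the aroyl and the one-carbon side chain separately to a preformed oxolane (two C–C bond formations, two independent stereochemical problems), this turns both into one ring. The forward reaction is an oxidative alkene cleavage that must leave two dialkoxyarenes and two benzyl ethers alone.

**13 ⇒ 12 ⇒ 9 + 10.** The bond between the alkene carbon and its arene is cut, via tertiary alcohol 12, to cyclobutanone 9 and aryl bromide 10 (as Grignard reagent 11). This removes half of the carbon atoms in one disconnection and uses the most electrophilic ketone class available. The forward dehydration must lose a proton from the cyclobutane methylene and not from the ring-fusion carbon.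

**9 ⇒ 6 (key disconnection).** Two bonds are cut at once: C3–C4 of the oxolane and the bond between the carbonyl carbon and the cyclobutane methylene. This opens both rings and leaves the acyclic amide 6, in which only C2 is stereogenic. A stepwise alternative (oxolane first, four-membered ring second) would need a [2+2] on a 2-aryl-2,5-dihydrofuran with a regiochemical question. The tethered version answers that question by construction. The forward step needs amide activation that tolerates an ionisable benzylic allylic ether, and facial control by C2.

**6 ⇒ 4 + 5.** The O–CH2 bond is cut to the allylic alcohol 4 and N,N-dimethylacrylamide 5. Cutting the other C–O bond (at C2) would require a stereocontrolled substitution at an ionisable centre. This cut leaves the stereocentre untouched. The forward reaction is an oxa-Michael addition of a hindered secondary alkoxide to a weak acceptor.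

**4 ⇒ 3 ⇒ 1 + 2.** The C2–vinyl bond is cut to aldehyde 1 and vinylmagnesium bromide 2. The racemic alcohol 3 is then resolved, since a lipase accepts aryl vinyl carbinols reliably and under neutral conditions. The price is that half of 3 is set aside as the acetate.

## Roads not taken

**Alternative 1:** Both aryl–carbon bonds (C2–aryl and carbonyl–aryl) are cut back to the lactone Weinreb amide A1, which already holds the oxolane carbons with C3/C4 trans. In the forward key step an excess of the aryllithium A2 would add at low temperature to the lactone carbonyl (stopping at the lactolate) and to the Weinreb amide (stopping at the chelated adduct), giving keto lactol A3 on work-up.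
- Merits: both identical arenes enter in one flask from one reagent, no four-membered ring is built and destroyed, and the C3/C4 relationship precedes any arene.
- Weak points: C2 arrives at the wrong oxidation level. Deoxygenation of the lactol (silane with a Lewis acid, through the oxocarbenium ion) delivers hydride anti to the C3 side chain, which places the aryl group cis to it, the opposite of what is needed. The same acidic medium threatens ionic reduction of the electron-rich aryl ketone and Paal–Knorr-type cyclodehydration of the ring-opened 1,4-dicarbonyl tautomer. A1 in enantiopure trans form is itself a multistep target.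
- Comparison: this road is more convergent and, counted from A1, shorter. The chosen plan sets against it a C2 configuration that comes with alcohol 4 and never has to be created on an oxocarbenium ion, and an end-game that is neutral or basic throughout.

**Alternative 2:** A cyclobutanone is used in the opposite sense, expanded instead of cleaved. The cut is at the ring oxygen, back to the prochiral cyclobutanone A4. In the forward key step a Baeyer–Villiger monooxygenase of the cyclohexanone monooxygenase class (NADPH, O2) inserts oxygen into one of the two enantiotopic C–C bonds and gives lactone A5 with C4 set.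
- Merits: it is a desymmetrisation, so no half of the material is discarded, which is better than the resolution in step 2 of the chosen plan. The enzyme oxidises the strained ketone and leaves the 1-arylethenyl group, the latent aroyl unit.
- Weak points: only one stereocentre and no C–C bond of the target is made. C3 still needs an enolate hydroxymethylation, C2 needs aryl addition to the lactone and lactol reduction (the same cis-selective hydride delivery as in Alternative 1), and the alkene must be cleaved. Acceptance of a bulky benzyloxyaryl-vinyl substituent by the enzyme and the sense of induction cannot be predicted without screening.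
- Comparison: this road is better in its source of asymmetry. The chosen plan offsets that with one step that builds the ring, the C3–C4 bond and the carbon skeleton of both side chains, and with relative configuration that settles by equilibrium.

**Alternative 3:** O1–C2 and C3–C4 are cut, a formal [3+2] of an O1–C5–C4 dipole with a C2–C3 acceptor. In the forward key step zerovalent palladium (Pd2(dba)3 with a chiral phosphoramidite) ionises the racemic vinyl carbonate A6 with loss of CO2, the alkoxide adds to benzylidene malonate A7, and the malonate carbanion closes on the π-allyl unit to give oxolane A8.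
- Merits: two fragments, each carrying one arene, are joined convergently. The ring and the C2 and C4 stereocentres form in one catalytic enantioselective step from racemic material, with no resolution.
- Weak points: A7 is an electron-rich, sluggish acceptor whose oxa-Michael adduct reverts easily. C3 emerges as a quaternary diester, so a hot dealkoxycarbonylation next to a β-alkoxy centre, an ester reduction and an alkene cleavage all remain, with C3 set only at a protonation. The required 2,4-cis relationship would depend on a ligand–substrate match that is untested for an aryl-substituted allyl unit.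
- Comparison: this road is superior in catalytic control of absolute configuration and in convergency. The chosen plan sets against it a shorter, milder sequence after ring formation (no decarboxylation, no ester reduction beside a latent ketone) and stereocentres fixed by thermodynamics instead of by a catalyst.

Key step: step 4

## Route

Remarks on the chemistry:
- Aldehyde 1 and bromide 10 are treated as purchasable; each is otherwise one O-benzylation away from isovanillin or 5-bromo-2-methoxyphenol.
- The carbinol centre of 12 is drawn as the expected convex-face adduct and is destroyed in step 6.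
- Ozonide 14 is drawn in its monomeric form with undefined bridgeheads.
- Oxolane numbering (O1, C2–C5) is used in the explanations.

Step 1
Reactants: 1 3-(benzyloxy)-4-methoxybenzaldehyde; 2 vinylmagnesium bromide
Product: 3 rac-1-[3-(benzyloxy)-4-methoxyphenyl]prop-2-en-1-ol
Conditions: THF, −20 °C → 0 °C; then H2O
Reagents that add atoms: none
Why: Grignard 1,2-addition to a non-enolisable aromatic aldehyde; the new centre forms racemic and is sorted in step 2, and the neutral quench keeps the acid-labile allylic benzylic alcohol from ionising.

Step 2
Reactants: 3 rac-1-[3-(benzyloxy)-4-methoxyphenyl]prop-2-en-1-ol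
Product: 4 (1S)-1-[3-(benzyloxy)-4-methoxyphenyl]prop-2-en-1-ol
Conditions: Novozym 435 (immobilised Candida antarctica lipase B), vinyl acetate, MTBE, 30 °C, stopped slightly beyond half conversion
Reagents that add atoms: none
Why: Lipase-catalysed kinetic resolution by irreversible transesterification; by the empirical size rule for secondary alcohols the enzyme should acylate the R enantiomer (aryl in the large pocket, vinyl in the medium one) and leave S-configured 4, which is separated from the acetate by chromatography; the medium is neutral, so the alcohol should neither racemise nor transpose.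

Step 3
Reactants: 4 (1S)-1-[3-(benzyloxy)-4-methoxyphenyl]prop-2-en-1-ol; 5 N,N-dimethylprop-2-enamide
Product: 6 N,N-dimethyl-3-{[(1S)-1-[3-(benzyloxy)-4-methoxyphenyl]prop-2-en-1-yl]oxy}propanamide
Conditions: KOtBu (10 mol %), 5 (3 equiv, added slowly), THF, 0 °C → rt
Reagents that add atoms: none
Why: Base-catalysed oxa-Michael addition of the alkoxide to the acrylamide; the amide enolate formed is protonated by further alcohol, so the base turns over, excess acceptor pushes the equilibrium, and no bond at the stereocentre is made or broken.

Step 4
Reactants: 6 N,N-dimethyl-3-{[(1S)-1-[3-(benzyloxy)-4-methoxyphenyl]prop-2-en-1-yl]oxy}propanamide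
Product: 9 (1S,2S,5R)-2-[3-(benzyloxy)-4-methoxyphenyl]-3-oxabicyclo[3.2.0]heptan-6-one, via keteniminium triflate 7 (not isolated), via cyclobutaniminium triflate 8 (not isolated)
Conditions: Tf2O (1.1 equiv), 2,4,6-collidine (1.3 equiv), ClCH2CH2Cl (0.05 M), −20 °C → 80 °C; then H2O, 40 °C
Reagents that add atoms: water, O
Why: This is an intramolecular keteniminium–alkene [2+2] cycloaddition, the amide-activation counterpart of the ketene cycloaddition, applied to a 3-(allyloxy)propanamide, a substrate type that is known to give 3-oxabicyclo[3.2.0]heptan-6-ones. The amide oxygen, the most nucleophilic site of 6, is triflated and the hindered, non-nucleophilic collidine removes an α-proton to give keteniminium ion 7. The terminal vinyl carbon attacks the central carbon of 7 while the enamine-type carbon bonds to the internal vinyl carbon in an asynchronous process, giving iminium salt 8, which water hydrolyses to ketone 9. The oxolane closes through the C3–C4 bond, 5-exo with respect to the alkene, and the four-membered ring closes through the bond from the iminium carbon to the former CH2 terminus; the three-atom tether permits only the fused bicyclo[3.2.0] connectivity and only a cis ring fusion, which fixes C4 relative to C3. C3 is set by the existing centre C2: the aryl group should take the convex face of the folding bicycle, away from the forming cyclobutane, so the cyclobutane methylene on C3 ends up trans to the aryl group. Chemoselectivity rests on the much higher nucleophilicity of the amide oxygen compared with the ether oxygen and the arenes, and on the absence of any acid stronger than collidinium triflate, which protects the ionisable C2–O bond. The facial selectivity need not be perfect, because C3 and C4 both become enolisable after step 7 and are equilibrated in step 8.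

Step 5
Reactants: 9 (1S,2S,5R)-2-[3-(benzyloxy)-4-methoxyphenyl]-3-oxabicyclo[3.2.0]heptan-6-one; 10 2-(benzyloxy)-4-bromo-1-methoxybenzene
Product: 12 (1S,2S,5R,6R)-2,6-bis[3-(benzyloxy)-4-methoxyphenyl]-3-oxabicyclo[3.2.0]heptan-6-ol, via arylmagnesium bromide 11 (not isolated)
Conditions: 10, Mg turnings, THF, rt; then added to 9 premixed with anhydrous CeCl3, THF, −78 °C; then H2O
Reagents that add atoms: none
Why: CeCl3-assisted Grignard 1,2-addition to a strained, highly electrophilic cyclobutanone, where the oxophilic additive and the low temperature suppress enolisation; attack should come from the convex face, but the carbinol configuration is irrelevant because the centre becomes trigonal in step 6.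

Step 6
Reactants: 12 (1S,2S,5R,6R)-2,6-bis[3-(benzyloxy)-4-methoxyphenyl]-3-oxabicyclo[3.2.0]heptan-6-ol
Product: 13 (1S,2S,5S)-2,6-bis[3-(benzyloxy)-4-methoxyphenyl]-3-oxabicyclo[3.2.0]hept-6-ene
Conditions: Burgess reagent (methyl N-(triethylammoniosulfonyl)carbamate), toluene, 50 °C
Reagents that add atoms: none
Why: Burgess dehydration of a tertiary benzylic alcohol under neutral conditions, so the C2–O1 bond is not exposed to acid; proton loss from the cyclobutane methylene is favoured because a double bond to the ring-fusion carbon would put a trigonal centre at the junction of the four- and five-membered rings.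

Step 7
Reactants: 13 (1S,2S,5S)-2,6-bis[3-(benzyloxy)-4-methoxyphenyl]-3-oxabicyclo[3.2.0]hept-6-ene
Product: 15 (2S,3S,4R)-4-[3-(benzyloxy)-4-methoxybenzoyl]-2-[3-(benzyloxy)-4-methoxyphenyl]oxolane-3-carbaldehyde, via ozonide 14 (not isolated)
Conditions: O3, CH2Cl2, −78 °C, Sudan Red 7B as end-point indicator; then PPh3, −78 °C → rt; crude product used directly
Reagents that add atoms: ozone, [O-][O+]=O
Why: Ozonolysis with reductive work-up: the strained, electron-rich styrene-type double bond should react far faster than the dialkoxyarenes or the benzyl ethers, the dye end point prevents an excess, and PPh3 reduces the ozonide to the ketone and the aldehyde; the ring-fusion centres are untouched, so the 3,4-cis keto aldehyde results.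

Step 8
Reactants: 15 (2S,3S,4R)-4-[3-(benzyloxy)-4-methoxybenzoyl]-2-[3-(benzyloxy)-4-methoxyphenyl]oxolane-3-carbaldehyde
Product: 16 (2S,3S,4S)-4-[3-(benzyloxy)-4-methoxybenzoyl]-2-[3-(benzyloxy)-4-methoxyphenyl]oxolane-3-carbaldehyde
Conditions: DBU (0.3 equiv), CH2Cl2, rt, under argon
Reagents that add atoms: none
Why: Base-mediated epimerisation through the enolates under thermodynamic control: C3 (α to the aldehyde) and C4 (α to the ketone) both exchange while C2 cannot, so the mixture should drain to the all-trans isomer relative to C2; ring opening by β-elimination of O1 is the reverse of a 5-endo-trig closure and is stereoelectronically disfavoured.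

Step 9
Reactants: 16 (2S,3S,4S)-4-[3-(benzyloxy)-4-methoxybenzoyl]-2-[3-(benzyloxy)-4-methoxyphenyl]oxolane-3-carbaldehyde
Product: 17 [3-(benzyloxy)-4-methoxyphenyl]{(3S,4R,5S)-5-[3-(benzyloxy)-4-methoxyphenyl]-4-(hydroxymethyl)oxolan-3-yl}methanone
Conditions: NaBH4 (1 equiv), EtOH/CH2Cl2 (3:7), −78 °C
Reagents that add atoms: none
Why: Chemoselective hydride reduction of an aldehyde beside a ketone at low temperature, helped here by the deactivated para-alkoxyaryl ketone; no stereocentre is formed, C3 is locked once its side chain is an alcohol, and the trans hydroxy ketone cannot close to a hemiketal without a strained trans-fused bicycle.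

Step 10
Reactants: 17 [3-(benzyloxy)-4-methoxyphenyl]{(3S,4R,5S)-5-[3-(benzyloxy)-4-methoxyphenyl]-4-(hydroxymethyl)oxolan-3-yl}methanone
Product: 18 (3-hydroxy-4-methoxyphenyl)[(3S,4R,5S)-5-(3-hydroxy-4-methoxyphenyl)-4-(hydroxymethyl)oxolan-3-yl]methanone
Conditions: H2 (1 atm), Pd/C (10 wt %), EtOAc, rt, stopped after uptake of two equivalents
Reagents that add atoms: none
Why: Hydrogenolysis of aryl benzyl ethers, which in a neutral aprotic solvent at atmospheric pressure should run well ahead of cleavage of the cyclic benzylic C2–O1 bond and of reduction of the electron-rich aryl ketone; no stereocentre is involved.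

## Compound list

1 | 3-(benzyloxy)-4-methoxybenzaldehyde | O=Cc1ccc(OC)c(OCc2ccccc2)c1 | starting material
2 | vinylmagnesium bromide | C=C[Mg]Br | starting material
3 | rac-1-[3-(benzyloxy)-4-methoxyphenyl]prop-2-en-1-ol | OC(c1ccc(OC)c(OCc2ccccc2)c1)C=C | intermediate
4 | (1S)-1-[3-(benzyloxy)-4-methoxyphenyl]prop-2-en-1-ol | O[C@H](c1ccc(OC)c(OCc2ccccc2)c1)C=C | intermediate
5 | N,N-dimethylprop-2-enamide (N,N-dimethylacrylamide) | C=CC(=O)N(C)C | starting material
6 | N,N-dimethyl-3-{[(1S)-1-[3-(benzyloxy)-4-methoxyphenyl]prop-2-en-1-yl]oxy}propanamide | CN(C)C(=O)CCO[C@H](c1ccc(OC)c(OCc2ccccc2)c1)C=C | intermediate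
7 | keteniminium triflate derived from 6 (not isolated) | C[N+](C)=C=CCO[C@H](c1ccc(OC)c(OCc2ccccc2)c1)C=C.[O-]S(=O)(=O)C(F)(F)F | intermediate
8 | N,N-dimethyl cyclobutaniminium triflate of 9 (not isolated) | C[N+](C)=C1[C@H]2CO[C@H](c3ccc(OC)c(OCc4ccccc4)c3)[C@H]2C1.[O-]S(=O)(=O)C(F)(F)F | intermediate
9 | (1S,2S,5R)-2-[3-(benzyloxy)-4-methoxyphenyl]-3-oxabicyclo[3.2.0]heptan-6-one (cis-fused, aryl on the convex face) | O=C1[C@H]2CO[C@H](c3ccc(OC)c(OCc4ccccc4)c3)[C@H]2C1 | intermediate
10 | 2-(benzyloxy)-4-bromo-1-methoxybenzene | COc1ccc(Br)cc1OCc1ccccc1 | starting material
11 | [3-(benzyloxy)-4-methoxyphenyl]magnesium bromide (not isolated) | COc1ccc([Mg]Br)cc1OCc1ccccc1 | intermediate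
12 | (1S,2S,5R,6R)-2,6-bis[3-(benzyloxy)-4-methoxyphenyl]-3-oxabicyclo[3.2.0]heptan-6-ol | O[C@@]1(c2ccc(OC)c(OCc3ccccc3)c2)[C@H]2CO[C@H](c3ccc(OC)c(OCc4ccccc4)c3)[C@H]2C1 | intermediate
13 | (1S,2S,5S)-2,6-bis[3-(benzyloxy)-4-methoxyphenyl]-3-oxabicyclo[3.2.0]hept-6-ene | COc1ccc(C2=C[C@H]3[C@@H]2CO[C@@H]3c2ccc(OC)c(OCc4ccccc4)c2)cc1OCc1ccccc1 | intermediate
14 | ozonide of 13, a 1,2,4-trioxolane spanning the former alkene carbons (not isolated; bridgeheads undefined) | COc1ccc(C23OC(OO2)[C@@H]2[C@@H](c4ccc(OC)c(OCc5ccccc5)c4)OC[C@@H]23)cc1OCc1ccccc1 | intermediate
15 | (2S,3S,4R)-4-[3-(benzyloxy)-4-methoxybenzoyl]-2-[3-(benzyloxy)-4-methoxyphenyl]oxolane-3-carbaldehyde (2,3-trans, 3,4-cis) | COc1ccc(C(=O)[C@H]2CO[C@H](c3ccc(OC)c(OCc4ccccc4)c3)[C@H]2C=O)cc1OCc1ccccc1 | intermediate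
16 | (2S,3S,4S)-4-[3-(benzyloxy)-4-methoxybenzoyl]-2-[3-(benzyloxy)-4-methoxyphenyl]oxolane-3-carbaldehyde (all-trans) | COc1ccc(C(=O)[C@@H]2CO[C@H](c3ccc(OC)c(OCc4ccccc4)c3)[C@H]2C=O)cc1OCc1ccccc1 | intermediate
17 | [3-(benzyloxy)-4-methoxyphenyl]{(3S,4R,5S)-5-[3-(benzyloxy)-4-methoxyphenyl]-4-(hydroxymethyl)oxolan-3-yl}methanone | COc1ccc(C(=O)[C@@H]2CO[C@H](c3ccc(OC)c(OCc4ccccc4)c3)[C@H]2CO)cc1OCc1ccccc1 | intermediate
18 | (3-hydroxy-4-methoxyphenyl)[(3S,4R,5S)-5-(3-hydroxy-4-methoxyphenyl)-4-(hydroxymethyl)oxolan-3-yl]methanone | COc1ccc(C(=O)[C@@H]2CO[C@H](c3ccc(OC)c(O)c3)[C@H]2CO)cc1O | target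

## Step count and least certain steps

Total: 10 steps. Longest linear sequence: 10 steps, from 1 to 18; bromide 10 enters as purchased in step 5.

**Step 4 (key step).** The most likely failure is fragmentation of the activated amide before it cyclises: loss of the benzylic allylic alkoxide by β-elimination from the α-deprotonated O-triflyl intermediate, or ionisation at C2. Both are helped by the fact that the allylic oxygen lowers the nucleophilicity of the vinyl group, and ionisation would also erode the configuration at C2. The fallback builds the oxolane first and the four-membered ring second. It sets out from 4, which is O-allylated (NaH, allyl bromide, THF, 0 °C) to 2-(benzyloxy)-1-methoxy-4-[(1S)-1-(prop-2-en-1-yloxy)prop-2-en-1-yl]benzene F1. Ring-closing metathesis with the second-generation Grubbs catalyst gives (2S)-2-[3-(benzyloxy)-4-methoxyphenyl]-2,5-dihydrofuran F2. Intermolecular [2+2] with dichloroketene (Cl3CCOCl, Zn–Cu couple, POCl3, Et2O) should add anti to the aryl group with the carbonyl carbon on the ring carbon remote from it, giving (1S,2S,5R)-2-[3-(benzyloxy)-4-methoxyphenyl]-7,7-dichloro-3-oxabicyclo[3.2.0]heptan-6-one F3. Dechlorination (Zn, NH4Cl, MeOH) returns to the route at 9. The orientation of the ketene addition rests on steric reasoning and would have to be confirmed.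

**Step 3.** The reversible addition of a hindered secondary alkoxide to a weak acceptor may stall. Forcing it invites base-induced 1,3-proton shift of the allylic alkoxide, which would also lower the enantiomeric purity, and oligomerisation of the acrylamide. The fallback sets out from 4 and uses a better acceptor under nucleophilic instead of basic catalysis. PMe3-catalysed oxa-Michael addition to methyl acrylate gives methyl 3-{[(1S)-1-[3-(benzyloxy)-4-methoxyphenyl]prop-2-en-1-yl]oxy}propanoate F4, and aminolysis with Me2NH·HCl and AlMe3 in toluene returns to the route at 6.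

**Step 6.** The elimination may lose regiocontrol (proton loss from the ring-fusion carbon), or the strongly stabilised 1-arylcyclobutyl cation may rearrange or open. Any adventitious acid would also epimerise C2. The fallback avoids the carbinol and the cation altogether and replaces steps 5 and 6. It sets out from 9: kinetic deprotonation at the cyclobutane methylene and O-triflation (KN(SiMe3)2, PhNTf2, THF, −78 °C) give (1S,2S,5R)-2-[3-(benzyloxy)-4-methoxyphenyl]-3-oxabicyclo[3.2.0]hept-6-en-6-yl trifluoromethanesulfonate F5. Suzuki coupling with purchased [3-(benzyloxy)-4-methoxyphenyl]boronic acid (Pd(PPh3)4, K3PO4, dioxane/H2O, 60 °C) returns to the route at 13.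

**Step 7.** Over-oxidation is the concern: attack of ozone on the dialkoxyarenes or oxidation of the benzyl ethers if the end point is overshot, and incomplete reduction of peroxidic oligomers. The fallback separates oxygenation from cleavage. It sets out from 13: dihydroxylation from the convex face (catalytic OsO4, N-methylmorpholine N-oxide, acetone/H2O) gives (1R,2S,5R,6S,7S)-2,6-bis[3-(benzyloxy)-4-methoxyphenyl]-3-oxabicyclo[3.2.0]heptane-6,7-diol F6. Glycol cleavage with NaIO4 (THF/H2O, pH 7 buffer) returns to the route at 15.

**Step 8.** The equilibration may not converge cleanly. The aldehyde α-centre C3 exchanges faster than the ketone α-centre C4, so isomers epimeric at C3 may persist. Prolonged base could also cause slow β-elimination with ring opening (loss of enantiomeric purity) or aldol self-condensation. The fallback reverses the order so that only C4 can move. It sets out from 15: reduction (NaBH4, EtOH/CH2Cl2, −78 °C) gives [3-(benzyloxy)-4-methoxyphenyl]{(3R,4R,5S)-5-[3-(benzyloxy)-4-methoxyphenyl]-4-(hydroxymethyl)oxolan-3-yl}methanone F7, which is expected to rest largely as its bicyclic hemiketal. Equilibration at C4 (DBU, THF, rt, or K2CO3 in MeOH) returns to the route at 17, bypassing 16. This order relies on the facial selectivity of step 4 for C3.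

## Further compounds

F1 | step 4 | 2-(benzyloxy)-1-methoxy-4-[(1S)-1-(prop-2-en-1-yloxy)prop-2-en-1-yl]benzene | C=CCO[C@H](c1ccc(OC)c(OCc2ccccc2)c1)C=C
F2 | step 4 | (2S)-2-[3-(benzyloxy)-4-methoxyphenyl]-2,5-dihydrofuran | C1=C[C@@H](c2ccc(OC)c(OCc3ccccc3)c2)OC1
F3 | step 4 | (1S,2S,5R)-2-[3-(benzyloxy)-4-methoxyphenyl]-7,7-dichloro-3-oxabicyclo[3.2.0]heptan-6-one | O=C1[C@H]2CO[C@H](c3ccc(OC)c(OCc4ccccc4)c3)[C@H]2C1(Cl)Cl
F4 | step 3 | methyl 3-{[(1S)-1-[3-(benzyloxy)-4-methoxyphenyl]prop-2-en-1-yl]oxy}propanoate | COC(=O)CCO[C@H](c1ccc(OC)c(OCc2ccccc2)c1)C=C
F5 | step 6 | (1S,2S,5R)-2-[3-(benzyloxy)-4-methoxyphenyl]-3-oxabicyclo[3.2.0]hept-6-en-6-yl trifluoromethanesulfonate | O=S(=O)(OC1=C[C@H]2[C@@H]1CO[C@@H]2c1ccc(OC)c(OCc2ccccc2)c1)C(F)(F)F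
F6 | step 7 | (1R,2S,5R,6S,7S)-2,6-bis[3-(benzyloxy)-4-methoxyphenyl]-3-oxabicyclo[3.2.0]heptane-6,7-diol (both hydroxy groups on the convex face) | O[C@]1(c2ccc(OC)c(OCc3ccccc3)c2)[C@H]2CO[C@H](c3ccc(OC)c(OCc4ccccc4)c3)[C@H]2[C@@H]1O
F7 | step 8 | [3-(benzyloxy)-4-methoxyphenyl]{(3R,4R,5S)-5-[3-(benzyloxy)-4-methoxyphenyl]-4-(hydroxymethyl)oxolan-3-yl}methanone | COc1ccc(C(=O)[C@H]2CO[C@H](c3ccc(OC)c(OCc4ccccc4)c3)[C@H]2CO)cc1OCc1ccccc1
A1 | alternative 1 | (3S,4R)-4-[(benzyloxy)methyl]-N-methoxy-N-methyl-5-oxooxolane-3-carboxamide | CON(C)C(=O)[C@@H]1COC(=O)[C@H]1COCc1ccccc1
A2 | alternative 1 | [3-(benzyloxy)-4-methoxyphenyl]lithium | [Li]c1ccc(OC)c(OCc2ccccc2)c1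
A3 | alternative 1 | [3-(benzyloxy)-4-methoxyphenyl]{(3S,4R)-5-[3-(benzyloxy)-4-methoxyphenyl]-4-[(benzyloxy)methyl]-5-hydroxyoxolan-3-yl}methanone (anomeric mixture) | COc1ccc(C(=O)[C@@H]2COC(O)(c3ccc(OC)c(OCc4ccccc4)c3)[C@H]2COCc2ccccc2)cc1OCc1ccccc1
A4 | alternative 2 | 3-{1-[3-(benzyloxy)-4-methoxyphenyl]ethenyl}cyclobutan-1-one | C=C(c1ccc(OC)c(OCc2ccccc2)c1)C1CC(=O)C1
A5 | alternative 2 | (4R)-4-{1-[3-(benzyloxy)-4-methoxyphenyl]ethenyl}oxolan-2-one | C=C(c1ccc(OC)c(OCc2ccccc2)c1)[C@@H]1COC(=O)C1
A6 | alternative 3 | rac-4-{1-[3-(benzyloxy)-4-methoxyphenyl]ethenyl}-1,3-dioxolan-2-one | C=C(c1ccc(OC)c(OCc2ccccc2)c1)C1COC(=O)O1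
A7 | alternative 3 | dimethyl 2-{[3-(benzyloxy)-4-methoxyphenyl]methylidene}propanedioate | COC(=O)C(=Cc1ccc(OC)c(OCc2ccccc2)c1)C(=O)OC
A8 | alternative 3 | dimethyl (2R,4S)-2-[3-(benzyloxy)-4-methoxyphenyl]-4-{1-[3-(benzyloxy)-4-methoxyphenyl]ethenyl}oxolane-3,3-dicarboxylate | C=C(c1ccc(OC)c(OCc2ccccc2)c1)[C@@H]1CO[C@H](c2ccc(OC)c(OCc3ccccc3)c2)C1(C(=O)OC)C(=O)OC
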